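Ring A is disconnected across C7–C8 and C5–C6. Its C6–C7 edge is an acetyl unit placed between C5, an ester carbon on C4a, and C8, the acidic side-chain methylene on C8a of an intact, enantiopure ring C. One operation acylates C8 with N-methoxy-N-methylacetamide, closes ring A by Claisen attack of C6 on C5 and aromatises to (R)-5,7-dihydroxy-8-prenylflavanone; the prenyl group is the remainder of the C8a side chain. The precursor is methyl (R)-6-(4-methylpent-3-enyl)-4-oxo-2-phenyl-2,3-dihydropyran-5-carboxylate, built from a prenylated acetoacetate and an (R)-3-silyloxy-3-phenylpropanoyl unit whose stereocentre comes from asymmetric hydrogenation. Exhaustive O-methylation completes the synthesis.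

Key step: step 7

Remark: flavanone numbering (O1, C2, C3, C4, C4a, C5–C8, C8a) is used for these atoms in every intermediate; the target SMILES defines C2 as R, and this descriptor is unchanged from hydroxy ester to pyranone to flavanone because the priority order O > phenyl > CH2 > H never changes.

Step 1
Reactants: 1 methyl acetoacetate; 2 prenyl bromide (1-bromo-3-methylbut-2-ene)
Product: 3 methyl 7-methyl-3-oxooct-6-enoate
Conditions: NaH, THF, 0 °C; n-BuLi, 0 °C; 2, 0 °C → rt; aq. HCl
Reagents that add atoms: none
Why: Dianion γ-alkylation of a β-keto ester, in which the terminal carbanion is far more nucleophilic than the stabilised central enolate carbon and displaces the primary allylic bromide by SN2 without allylic transposition.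

Step 2
Reactants: 4 methyl benzoylacetate (methyl 3-oxo-3-phenylpropanoate)
Product: 5 methyl (3R)-3-hydroxy-3-phenylpropanoate
Conditions: H2 (50 atm), RuCl2[(S)-BINAP] (0.5 mol %), MeOH, 50 °C
Reagents that add atoms: none
Why: Noyori asymmetric hydrogenation of a β-keto ester, in which chelation of the keto ester to the ruthenium hydride fixes the face of hydride delivery; the (S)-ligand is expected to give the 3R alcohol (the spatial sense that gives (S)-3-hydroxybutanoate, named R here because phenyl outranks CH2CO2Me), which sets the only stereocentre of the route.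

Step 3
Reactants: 5 methyl (3R)-3-hydroxy-3-phenylpropanoate
Product: 6 methyl (3R)-3-[tert-butyl(dimethyl)silyl]oxy-3-phenylpropanoate
Conditions: TBSCl, imidazole, DMF, rt
Reagents that add atoms: tert-butyl(chloro)dimethylsilane, CC(C)(C)[Si](C)(C)Cl
Why: Imidazole-promoted silylation of a secondary alcohol, needed so that the carboxyl group can later be activated without self-acylation; the stereocentre is not touched.

Step 4
Reactants: 6 methyl (3R)-3-[tert-butyl(dimethyl)silyl]oxy-3-phenylpropanoate
Product: 7 (3R)-3-[tert-butyl(dimethyl)silyl]oxy-3-phenylpropanoic acid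
Conditions: LiOH·H2O, THF/MeOH/H2O, 0 °C → rt; 1 M HCl to pH 3–4, 0 °C
Reagents that add atoms: lithium hydroxide, [Li+].[OH-]
Why: Saponification of a methyl ester under conditions mild enough that the silyl ether should stay on and E1cB loss of silanolate to cinnamate is not expected; the stereocentre carries no acidic hydrogen and is unaffected.

Step 5
Reactants: 7 (3R)-3-[tert-butyl(dimethyl)silyl]oxy-3-phenylpropanoic acid; 3 methyl 7-methyl-3-oxooct-6-enoate
Product: 9 methyl (5R)-5-[tert-butyl(dimethyl)silyl]oxy-2-(5-methylhex-4-enoyl)-3-oxo-5-phenylpentanoate, via acid chloride 8 (not isolated)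
Conditions: 7, 1-chloro-N,N,2-trimethylprop-1-en-1-amine, CH2Cl2, 0 °C → rt; then 3, MgCl2, pyridine, CH2Cl2, 0 °C → rt
Reagents that add atoms: none
Why: The α-chloroenamine converts the acid into its chloride without HCl, and the magnesium chelate of the β-keto ester (soft enolisation with MgCl2/pyridine) is acylated at carbon, the established C-acylation route to 2-acyl-3-oxo esters.

Step 6
Reactants: 9 methyl (5R)-5-[tert-butyl(dimethyl)silyl]oxy-2-(5-methylhex-4-enoyl)-3-oxo-5-phenylpentanoate
Product: 11 methyl (2R)-6-(4-methylpent-3-enyl)-4-oxo-2-phenyl-2,3-dihydro-4H-pyran-5-carboxylate, via hydroxy triketo ester 10 (not isolated)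
Conditions: 48% aq. HF, MeCN, 0 °C → rt; then TsOH·H2O (cat.), 4 Å MS, CH2Cl2, rt
Reagents that add atoms: none
Why: Fluoride removes the silyl group, and the freed hydroxyl adds to the side-chain ketone (6-exo-trig hemiketalisation) and loses water to give the conjugated vinylogous ester, the usual acid-mediated cyclodehydration of hydroxy 1,3-diketones to 2,3-dihydropyran-4-ones; the benzylic C–O bond is never broken, so C2 stays R.

Step 7
Reactants: 11 methyl (2R)-6-(4-methylpent-3-enyl)-4-oxo-2-phenyl-2,3-dihydro-4H-pyran-5-carboxylate; 12 N-methoxy-N-methylacetamide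
Product: 14 (2R)-5,7-dihydroxy-8-(3-methylbut-2-enyl)-2-phenylchroman-4-one, via C8-acetyl ketone 13 (not isolated)
Conditions: LiN(SiMe3)2 (1.05 equiv), THF, −78 °C; 12 (1.3 equiv); LiN(SiMe3)2 (2.3 equiv), −78 °C → rt; AcOH, −78 °C
Reagents that add atoms: none
Why: Proposed new method: LiN(SiMe3)2 removes a C8 proton of 11 (the side-chain CH2 on C8a, doubly vinylogous to the C4 ketone and the C5 ester), the extended enolate adds through C8 to amide 12, and a second deprotonation at C8 expels LiN(OMe)Me from the adduct (E1cB) to give the enolate of methyl ketone 13, whose C6 methyl group is then deprotonated at equilibrium so that C6 attacks the ester carbon C5, methoxide leaves and two enolisations aromatise ring A as the 5,7-diphenoxide. The closest known reaction type is the acylation–Dieckmann benzannulation of ortho-toluate anions with acetyl donors to 1,3-dihydroxynaphthalenes, with the C4a=C8a enol-ether double bond of ring C in the role of the arene. Ring A closes by a 6-exo-trig Claisen (Dieckmann) attack of C6 on C5, possible because C5 and C8 are held cis on the C4a=C8a bond. No stereocentre is formed, and C2 is only carried through. The step needs deprotonation at C8 and not at C3 (a C3 enolate would expel O1, open ring C and racemise C2) and C- over O-attack in both acylations; the much higher acidity of C8–H toward a weak, hindered amide base, the fact that the C4 carbonyl no longer acidifies C3 once it is part of the C8 anion or of the diphenoxide, and the irreversible aromatisation that drains the C-cyclisation pathway should secure this.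

Step 8
Reactants: 14 (2R)-5,7-dihydroxy-8-(3-methylbut-2-enyl)-2-phenylchroman-4-one
Product: 15 (2R)-5,7-dimethoxy-8-(3-methylbut-2-enyl)-2-phenylchroman-4-one
Conditions: MeI (excess), Ag2O, DMF, rt, dark
Reagents that add atoms: iodomethane, CI
Why: Purdie methylation, in which Ag2O-assisted O-alkylation with MeI etherifies the free 7-hydroxyl and, with excess reagent in DMF, the hydrogen-bonded 5-hydroxyl under conditions too weakly basic to enolise C3, so ring C should stay closed and C2 should stay R.

Compound list
1 | methyl acetoacetate | COC(=O)CC(C)=O | starting material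
2 | prenyl bromide (1-bromo-3-methylbut-2-ene) | CC(C)=CCBr | starting material
3 | methyl 7-methyl-3-oxooct-6-enoate | COC(=O)CC(=O)CCC=C(C)C | intermediate
4 | methyl benzoylacetate | COC(=O)CC(=O)c1ccccc1 | starting material
5 | methyl (3R)-3-hydroxy-3-phenylpropanoate | COC(=O)C[C@@H](O)c1ccccc1 | intermediate
6 | methyl (3R)-3-[tert-butyl(dimethyl)silyl]oxy-3-phenylpropanoate | COC(=O)C[C@@H](O[Si](C)(C)C(C)(C)C)c1ccccc1 | intermediate
7 | (3R)-3-[tert-butyl(dimethyl)silyl]oxy-3-phenylpropanoic acid | OC(=O)C[C@@H](O[Si](C)(C)C(C)(C)C)c1ccccc1 | intermediate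
8 | (3R)-3-[tert-butyl(dimethyl)silyl]oxy-3-phenylpropanoyl chloride (not isolated) | ClC(=O)C[C@@H](O[Si](C)(C)C(C)(C)C)c1ccccc1 | intermediate
9 | methyl (5R)-5-[tert-butyl(dimethyl)silyl]oxy-2-(5-methylhex-4-enoyl)-3-oxo-5-phenylpentanoate (drawn as the triketo tautomer; C2 is enolised and configurationally labile) | COC(=O)C(C(=O)CCC=C(C)C)C(=O)C[C@@H](O[Si](C)(C)C(C)(C)C)c1ccccc1 | intermediate
10 | methyl (5R)-5-hydroxy-2-(5-methylhex-4-enoyl)-3-oxo-5-phenylpentanoate (not isolated) | COC(=O)C(C(=O)CCC=C(C)C)C(=O)C[C@@H](O)c1ccccc1 | intermediate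
11 | methyl (2R)-6-(4-methylpent-3-enyl)-4-oxo-2-phenyl-2,3-dihydro-4H-pyran-5-carboxylate | O1[C@@H](c2ccccc2)CC(=O)C(C(=O)OC)=C1CCC=C(C)C | intermediate
12 | N-methoxy-N-methylacetamide | CON(C)C(C)=O | starting material
13 | methyl (2R)-6-(6-methyl-2-oxohept-5-en-3-yl)-4-oxo-2-phenyl-2,3-dihydro-4H-pyran-5-carboxylate (not isolated; present as its enolate, side-chain CH centre labile) | O1[C@@H](c2ccccc2)CC(=O)C(C(=O)OC)=C1C(C(C)=O)CC=C(C)C | intermediate
14 | (2R)-5,7-dihydroxy-8-(3-methylbut-2-enyl)-2-phenylchroman-4-one ((R)-5,7-dihydroxy-8-prenylflavanone) | Oc1cc(O)c2c(c1CC=C(C)C)O[C@@H](c1ccccc1)CC2=O | intermediate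
15 | (2R)-5,7-dimethoxy-8-(3-methylbut-2-enyl)-2-phenylchroman-4-one | COc1cc(OC)c2c(c1CC=C(C)C)O[C@@H](c1ccccc1)CC2=O | target

Total step count: 8.
Longest linear sequence: 7 steps (steps 2 to 8, from methyl benzoylacetate 4).

Steps most likely to fail

Step 7. The base may remove a C3 proton, which would open ring C by loss of O1 and erode the configuration at C2. The cascade may stall at the amide adduct or at the ketone stage. The ketone enolate may close through oxygen to a lactone and not through C6. The fallback uses only known reaction types, sets out from prenyl bromide 2 and comes back to the route at target 15. Commercial 2,4,6-trihydroxyacetophenone is C-prenylated with 2 (aq. KOH, 0 °C) to give 1-[2,4,6-trihydroxy-3-(3-methylbut-2-enyl)phenyl]ethanone F1. Me2SO4 (2 equiv) and K2CO3 in acetone should methylate the 4-hydroxyl and the unhindered 6-hydroxyl and leave the prenyl-flanked, hydrogen-bonded 2-hydroxyl, giving 1-[2-hydroxy-4,6-dimethoxy-3-(3-methylbut-2-enyl)phenyl]ethanone F2. Condensation with N,N-dimethylformamide dimethyl acetal gives (2E)-3-(dimethylamino)-1-[2-hydroxy-4,6-dimethoxy-3-(3-methylbut-2-enyl)phenyl]prop-2-en-1-one F3, which dilute HCl in CH2Cl2 closes to 5,7-dimethoxy-8-(3-methylbut-2-enyl)-4H-chromen-4-one F4. Asymmetric conjugate addition of phenylboronic acid to F4, catalysed by Pd(OCOCF3)2 and t-BuPyOx (NH4PF6, H2O, 1,2-dichloroethane, 60 °C), then gives 15; the ligand enantiomer is chosen to deliver phenyl to the face that gives 2R.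

Step 6. The freed hydroxyl may lactonise onto the methyl ester instead of adding to the ketone, the benzylic oxygen may be lost by β-elimination to a cinnamoyl compound, or acid may cyclise the trisubstituted alkene onto an enol oxygen. The fallback sets out from keto ester 3 (with acid chloride 8 generated from 7 as in step 5) and comes back at 11. Compound 3 is condensed with pyrrolidine (toluene, cat. AcOH, removal of water) to give methyl (2E)-7-methyl-3-(pyrrolidin-1-yl)octa-2,6-dienoate F5. F5 is C-acylated with 8 (Et3N, CH2Cl2, 0 °C) to give methyl (5R)-5-[tert-butyl(dimethyl)silyl]oxy-2-[5-methyl-1-(pyrrolidin-1-yl)hex-4-enylidene]-3-oxo-5-phenylpentanoate F6. Desilylation with aq. HF in MeCN gives methyl (5R)-5-hydroxy-2-[5-methyl-1-(pyrrolidin-1-yl)hex-4-enylidene]-3-oxo-5-phenylpentanoate F7 in the flask. Its hydroxyl adds to the amine-bearing carbon and expels pyrrolidine (addition–elimination on an enaminone) to give 11. The amine marks the only electrophilic carbon, so the ester cannot compete and no free tricarbonyl compound is exposed to acid.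

Step 5. The acid chloride may lose silanol through ketene formation or β-elimination, or the enolate may be acylated on oxygen. The fallback reverses the roles of the two fragments, sets out from acid 7 and comes back at 9. Acid 7 is activated with 1,1'-carbonyldiimidazole to give (3R)-3-[tert-butyl(dimethyl)silyl]oxy-1-(imidazol-1-yl)-3-phenylpropan-1-one F8. F8 is homologated with the magnesium salt of methyl hydrogen malonate (methyl potassium malonate, MgCl2, Et3N, THF; decarboxylative Claisen condensation) to give methyl (5R)-5-[tert-butyl(dimethyl)silyl]oxy-3-oxo-5-phenylpentanoate F9. The magnesium chelate of F9 (MgCl2, pyridine, CH2Cl2) is C-acylated with 5-methylhex-4-enoyl chloride F10, made from commercial 5-methylhex-4-enoic acid with oxalyl chloride and cat. DMF, to give 9. The β-silyloxy acyl unit is then never an acid chloride, and the acid chloride used carries no β-leaving group.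

Further compounds
F1 | step 7 | 1-[2,4,6-trihydroxy-3-(3-methylbut-2-enyl)phenyl]ethanone | CC(=O)c1c(O)cc(O)c(CC=C(C)C)c1O
F2 | step 7 | 1-[2-hydroxy-4,6-dimethoxy-3-(3-methylbut-2-enyl)phenyl]ethanone | CC(=O)c1c(OC)cc(OC)c(CC=C(C)C)c1O
F3 | step 7 | (2E)-3-(dimethylamino)-1-[2-hydroxy-4,6-dimethoxy-3-(3-methylbut-2-enyl)phenyl]prop-2-en-1-one | CN(C)/C=C/C(=O)c1c(OC)cc(OC)c(CC=C(C)C)c1O
F4 | step 7 | 5,7-dimethoxy-8-(3-methylbut-2-enyl)-4H-chromen-4-one | COc1cc(OC)c2c(c1CC=C(C)C)OC=CC2=O
F5 | step 6 | methyl (2E)-7-methyl-3-(pyrrolidin-1-yl)octa-2,6-dienoate | COC(=O)/C=C(/N1CCCC1)CCC=C(C)C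
F6 | step 6 | methyl (5R)-5-[tert-butyl(dimethyl)silyl]oxy-2-[5-methyl-1-(pyrrolidin-1-yl)hex-4-enylidene]-3-oxo-5-phenylpentanoate (push–pull alkene, geometry not fixed) | COC(=O)C(=C(N1CCCC1)CCC=C(C)C)C(=O)C[C@@H](O[Si](C)(C)C(C)(C)C)c1ccccc1
F7 | step 6 | methyl (5R)-5-hydroxy-2-[5-methyl-1-(pyrrolidin-1-yl)hex-4-enylidene]-3-oxo-5-phenylpentanoate | COC(=O)C(=C(N1CCCC1)CCC=C(C)C)C(=O)C[C@@H](O)c1ccccc1
F8 | step 5 | (3R)-3-[tert-butyl(dimethyl)silyl]oxy-1-(imidazol-1-yl)-3-phenylpropan-1-one | O=C(C[C@@H](O[Si](C)(C)C(C)(C)C)c1ccccc1)n1ccnc1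
F9 | step 5 | methyl (5R)-5-[tert-butyl(dimethyl)silyl]oxy-3-oxo-5-phenylpentanoate | COC(=O)CC(=O)C[C@@H](O[Si](C)(C)C(C)(C)C)c1ccccc1
F10 | step 5 | 5-methylhex-4-enoyl chloride | CC(C)=CCCC(Cl)=O
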